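**Strategy.** The route rests on cutting the tetrahydrofuran (O1, C2 bearing the catechol, C3 bearing CH2OH, C4 the tertiary carbinol, C5 an unsubstituted CH2) at C2–C3 and O1–C5. The feature exploited is the C4(OH)–C5H2–O1 unit: it is what remains when an allylsilane adds through its γ-carbon to an aldehyde, silicon migrates to the central carbon and the alkoxide closes on the former CH2Si carbon. One enantioselective [3+2] annulation therefore builds the ring, both bonds and all three stereocentres, with C4–Si as a masked hydroxyl. Its precursor is the Z allylsilane PhMe2SiCH2–C(CH2Ar)=CH–CH2OTBDPS (CH2Si cis to CH2O), paired with 3,4-bis(benzyloxy)benzaldehyde.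

Key step: step 5

Remark on notation: ring atoms are numbered O1, C2 (aryl), C3 (CH2O), C4 (quaternary), C5 (CH2) throughout; Ar′ = 3,4-dimethoxyphenyl; TBDPS = tert-butyldiphenylsilyl.

The enantiomer of the ligand, 2,6-bis(4-isopropyl-4,5-dihydrooxazol-2-yl)pyridine, is chosen to steer attack to the Re face of the aldehyde, which gives 2R.

**Step 1**
Reactants: 1 prop-2-yn-1-ol; 2 3,4-dimethoxybenzyl bromide
Product: 4 4-(3,4-dimethoxyphenyl)but-2-yn-1-ol, via the bis(bromomagnesium) derivative of propargyl alcohol 3 (not isolated)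
Conditions: EtMgBr (2.2 equiv), THF, 0 °C to rt; CuCl (10 mol %), then 2, rt to 50 °C; aq. NH4Cl
Reagents that add atoms: none
Why: Copper-catalysed alkylation of an alkynyl Grignard reagent with a benzylic bromide (Grignard cross-coupling): the acetylide carbon of 3 is far more nucleophilic than its magnesium alkoxide, so the alcohol needs no protection and no stereo element is created.

**Step 2**
Reactants: 4 4-(3,4-dimethoxyphenyl)but-2-yn-1-ol
Product: 6 (Z)-4-(3,4-dimethoxyphenyl)-3-iodobut-2-en-1-ol, via the cyclic sodium vinylalanate 5 (not isolated)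
Conditions: NaAlH2(OCH2CH2OMe)2 (1.5 equiv), THF, 0 °C to rt; EtOAc, −78 °C; I2, THF, −78 to 0 °C; aq. Na2S2O3, aq. potassium sodium tartrate
Reagents that add atoms: iodine, II
Why: Hydroxyl-directed trans-hydroalumination of a propargylic alcohol followed by iodinolysis: hydride goes to C2 and aluminium to C3 within the five-membered alanate 5, and C–Al to C–I exchange with retention leaves iodine cis to CH2OH, fixing the Z geometry that later decides the configuration at C4.

**Step 3**
Reactants: 6 (Z)-4-(3,4-dimethoxyphenyl)-3-iodobut-2-en-1-ol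
Product: 7 (Z)-tert-butyl{[4-(3,4-dimethoxyphenyl)-3-iodobut-2-en-1-yl]oxy}diphenylsilane
Conditions: TBDPSCl, imidazole, CH2Cl2, 0 °C to rt
Reagents that add atoms: tert-butyl(chloro)diphenylsilane, CC(C)(C)[Si](Cl)(c1ccccc1)c1ccccc1
Why: Imidazole-promoted silylation of a primary alcohol; the bulky, weakly Lewis-basic TBDPS ether is chosen because it cannot compete for the Lewis acid or take part in cation chemistry in step 5 and is shed in the same operation as the silicon oxidation in step 6.

**Step 4**
Reactants: 7 (Z)-tert-butyl{[4-(3,4-dimethoxyphenyl)-3-iodobut-2-en-1-yl]oxy}diphenylsilane; 8 (chloromethyl)dimethyl(phenyl)silane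
Product: 10 (Z)-[4-(tert-butyldiphenylsilyloxy)-2-(3,4-dimethoxybenzyl)but-2-enyl]dimethyl(phenyl)silane, via the silylmethyl Grignard reagent 9 (not isolated)
Conditions: 8, Mg, THF, reflux; then 7, Pd(PPh3)4 (5 mol %), THF, 0 °C to rt
Reagents that add atoms: none
Why: Kumada–Corriu coupling of a vinyl iodide with a silylmethyl Grignard reagent that has no β-hydrogen; oxidative addition and reductive elimination at palladium retain the alkene geometry, so CH2Si replaces iodine cis to CH2OTBDPS.

**Step 5**
Reactants: 10 (Z)-[4-(tert-butyldiphenylsilyloxy)-2-(3,4-dimethoxybenzyl)but-2-enyl]dimethyl(phenyl)silane; 11 3,4-bis(benzyloxy)benzaldehyde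
Product: 12 (2R,3R,4R)-2-[3,4-bis(benzyloxy)phenyl]-3-[(tert-butyldiphenylsilyloxy)methyl]-4-(3,4-dimethoxybenzyl)-4-[dimethyl(phenyl)silyl]tetrahydrofuran (aryl, CH2O and silyl all cis)
Conditions: Sc(OTf)3 (10 mol %), iPr-pybox (12 mol %, the enantiomer that gives 2R), NaSbF6 (20 mol %), 4 Å MS, CH2Cl2, −20 °C
Reagents that add atoms: none
Why: Proposed new method: the cationic scandium–pybox complex binds the aldehyde oxygen, the alkene carbon bearing CH2OTBDPS attacks the Re face of the carbonyl anti to the C–Si bond (anti SE2′) to form C2–C3, the resulting tertiary β-silyl cation at C4 is bridged by silicon on the face opposite the new bond, and the scandium alkoxide opens this siliranium ion at its primary carbon C5 with inversion, forming O1–C5 and leaving silicon on C4. The closest known chemistry is the Lewis-acid [3+2] annulation of allylsilanes with aldehydes through a 1,2-silyl shift and its Sc(OTf)3–pybox enantioselective form with chelating isatins, while pybox complexes of trivalent indium are known to differentiate the faces of simple aryl aldehydes in allylstannane additions; new here is a one-point-binding aryl aldehyde combined with a 2,3-disubstituted allylsilane that places silicon on a quaternary carbon. The one ring closes by intramolecular SN2 opening of the three-membered siliranium ring at C5 (a 5-endo-type opening), in competition with 4-exo attack at C4 to an oxetane, which the unhindered primary C5 should disfavour. C2 is set by the ligand-controlled choice of aldehyde face, C3 by the open antiperiplanar transition state in which the aryl group lies next to the small γ-hydrogen (syn adduct, so aryl and CH2O are cis), and C4 by the Z alkene geometry together with the anti relationship between C–C bond formation and silicon migration, which puts silicon cis to CH2OTBDPS. The step needs annulation to beat loss of silicon to the homoallylic alcohol, which the hindered PhMe2Si group, the non-nucleophilic SbF6 counter-ion and the bulky silyl ether (no ether participation, no 1,4-elimination) are chosen to secure, and it needs Re-face selectivity, for which the ligand alone is responsible.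

**Step 6**
Reactants: 12 (2R,3R,4R)-2-[3,4-bis(benzyloxy)phenyl]-3-[(tert-butyldiphenylsilyloxy)methyl]-4-(3,4-dimethoxybenzyl)-4-[dimethyl(phenyl)silyl]tetrahydrofuran
Product: 14 (2R,3R,4R)-2-[3,4-bis(benzyloxy)phenyl]-4-(3,4-dimethoxybenzyl)-3-(hydroxymethyl)tetrahydrofuran-4-ol, via the desilylated primary alcohol 13 (not isolated)
Conditions: t-BuOOH, KH, NMP, 0 °C to rt; then Bu4NF, 70 °C
Reagents that add atoms: tert-butyl hydroperoxide, CC(C)(C)OO
Why: Fleming–Tamao oxidation in its basic peroxide–fluoride form for hindered phenylsilanes: fluoride first frees the primary alcohol (13), the phenyl group is cleaved from silicon and the tertiary C4 migrates from silicon to peroxide oxygen with retention, so the hydroxyl ends cis to CH2OH while aryl benzyl and methyl ethers are untouched.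

**Step 7**
Reactants: 14 (2R,3R,4R)-2-[3,4-bis(benzyloxy)phenyl]-4-(3,4-dimethoxybenzyl)-3-(hydroxymethyl)tetrahydrofuran-4-ol
Product: 15 (2R,3R,4R)-2-(3,4-dihydroxyphenyl)-4-(3,4-dimethoxybenzyl)-3-(hydroxymethyl)tetrahydrofuran-4-ol (target)
Conditions: H2 (1 atm), 10% Pd/C, EtOAc–EtOH, rt
Reagents that add atoms: none
Why: Catalytic hydrogenolysis of the two phenolic benzyl ethers under neutral conditions at atmospheric pressure, which is much faster than cleavage of the benzylic C2–O1 ring bond; no stereocentre is involved.

**Compound list**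
1 | prop-2-yn-1-ol (propargyl alcohol) | C#CCO | starting material
2 | 3,4-dimethoxybenzyl bromide | COc1ccc(CBr)cc1OC | starting material
3 | bromomagnesium 3-(bromomagnesio)prop-2-yn-1-olate | Br[Mg]C#CCO[Mg]Br | intermediate (not isolated)
4 | 4-(3,4-dimethoxyphenyl)but-2-yn-1-ol | COc1ccc(CC#CCO)cc1OC | intermediate
5 | cyclic sodium vinylalanate: Al bound to the chain oxygen, to C3 of the butenyl chain and to two 2-methoxyethoxy groups (five-membered 1-oxa-2-aluminacyclopent-3-ene) | [Na+].COCCO[Al-]1(OCCOC)OCC=C1Cc1ccc(OC)c(OC)c1 | intermediate (not isolated)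
6 | (Z)-4-(3,4-dimethoxyphenyl)-3-iodobut-2-en-1-ol (I cis to CH2OH) | OC/C=C(\I)Cc1ccc(OC)c(OC)c1 | intermediate
7 | (Z)-tert-butyl{[4-(3,4-dimethoxyphenyl)-3-iodobut-2-en-1-yl]oxy}diphenylsilane | CC(C)(C)[Si](c1ccccc1)(c1ccccc1)OC/C=C(\I)Cc1ccc(OC)c(OC)c1 | intermediate
8 | (chloromethyl)dimethyl(phenyl)silane | C[Si](C)(CCl)c1ccccc1 | starting material
9 | {[dimethyl(phenyl)silyl]methyl}magnesium chloride | C[Si](C)(C[Mg]Cl)c1ccccc1 | intermediate (not isolated)
10 | (Z)-[4-(tert-butyldiphenylsilyloxy)-2-(3,4-dimethoxybenzyl)but-2-enyl]dimethyl(phenyl)silane (CH2Si cis to CH2O) | C[Si](C)(c1ccccc1)C/C(Cc1ccc(OC)c(OC)c1)=C\CO[Si](c1ccccc1)(c1ccccc1)C(C)(C)C | intermediate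
11 | 3,4-bis(benzyloxy)benzaldehyde | O=Cc1ccc(OCc2ccccc2)c(OCc2ccccc2)c1 | starting material
12 | (2R,3R,4R)-2-[3,4-bis(benzyloxy)phenyl]-3-[(tert-butyldiphenylsilyloxy)methyl]-4-(3,4-dimethoxybenzyl)-4-[dimethyl(phenyl)silyl]tetrahydrofuran | COc1ccc(C[C@]2([Si](C)(C)c3ccccc3)CO[C@@H](c3ccc(OCc4ccccc4)c(OCc4ccccc4)c3)[C@H]2CO[Si](c2ccccc2)(c2ccccc2)C(C)(C)C)cc1OC | intermediate
13 | [(2R,3R,4R)-2-[3,4-bis(benzyloxy)phenyl]-4-(3,4-dimethoxybenzyl)-4-[dimethyl(phenyl)silyl]tetrahydrofuran-3-yl]methanol | COc1ccc(C[C@]2([Si](C)(C)c3ccccc3)CO[C@@H](c3ccc(OCc4ccccc4)c(OCc4ccccc4)c3)[C@H]2CO)cc1OC | intermediate (not isolated)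
14 | (2R,3R,4R)-2-[3,4-bis(benzyloxy)phenyl]-4-(3,4-dimethoxybenzyl)-3-(hydroxymethyl)tetrahydrofuran-4-ol | COc1ccc(C[C@]2(O)CO[C@@H](c3ccc(OCc4ccccc4)c(OCc4ccccc4)c3)[C@H]2CO)cc1OC | intermediate
15 | (2R,3R,4R)-2-(3,4-dihydroxyphenyl)-4-(3,4-dimethoxybenzyl)-3-(hydroxymethyl)tetrahydrofuran-4-ol, i.e. 4-[(2R,3R,4R)-4-(3,4-dimethoxybenzyl)-4-hydroxy-3-(hydroxymethyl)oxolan-2-yl]benzene-1,2-diol | COc1ccc(C[C@]2(O)CO[C@@H](c3ccc(O)c(O)c3)[C@H]2CO)cc1OC | target

**Step count.** Total: 7 steps. Longest linear sequence: 7 steps (1 to 15 through steps 1–7; 8 and 11 enter as purchased materials).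

**Steps most likely to fail**

Step 5 (proposed new method). The singly coordinated aldehyde may not be held rigidly enough in the chiral pocket, so that facial selectivity is poor, or the mild catalyst may allow silicon to be lost before the ring closes. The fallback obtains absolute configuration by resolution instead of catalyst control. Setting out from 10 and 11, the annulation is run in its documented achiral form with a stoichiometric Lewis acid (BF3·OEt2, CH2Cl2, −78 °C). Under the same stereochemical rules this should give the racemic all-cis silyl tetrahydrofuran F1. The enantiomers are then separated by preparative chromatography on a chiral stationary phase (cellulose tris(3,5-dimethylphenylcarbamate), supercritical CO2–MeOH). The 2R,3R,4R enantiomer is compound 12, where the route is rejoined.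

Step 6. Cleavage of the Si–phenyl bond or migration of the hindered tertiary carbon may be too slow, and prolonged heating in base may instead cause β-elimination of silicon with rupture of the C5–O1 bond. The fallback uses the cis CH2OH group as an internal nucleophile. Setting out from 12, Bu4NF (THF, rt) gives the primary alcohol 13, this time isolated. With t-BuOK in DMSO at rt its alkoxide should displace phenyl from silicon intramolecularly (benzene is lost) to give the cis-fused cyclic siloxane F2. This alkoxysilane is then oxidised under ordinary Tamao conditions (H2O2, KF, KHCO3, THF–MeOH, 40 °C) with retention, returning to the route at 14.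

Step 7. Hydrogenolysis of the benzylic C2–O1 ring bond may compete with O-debenzylation and open the ring, and the catechol may oxidise in air during isolation. The fallback changes the catechol protection to allyl so that no hydrogen is needed. 3,4-Bis(allyloxy)benzaldehyde F3 (from 3,4-dihydroxybenzaldehyde, allyl bromide, K2CO3, DMF) replaces 11. Setting out from 10, the conditions of step 5 should give the allyl-protected silyl tetrahydrofuran F4. The conditions of step 6 should then give, via the allyl-protected primary alcohol F5 (not isolated), the allyl-protected diol F6. Deallylation with Pd(PPh3)4 (5 mol %) and morpholine in degassed THF at rt returns to the route at the target 15.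

**Further compounds**
F1 | step 5 | racemic 12, relative configuration 2R*,3R*,4R* (SMILES drawn for the 2R,3R,4R member of the 1:1 pair) | COc1ccc(C[C@]2([Si](C)(C)c3ccccc3)CO[C@@H](c3ccc(OCc4ccccc4)c(OCc4ccccc4)c3)[C@H]2CO[Si](c2ccccc2)(c2ccccc2)C(C)(C)C)cc1OC
F2 | step 6 | cis-fused cyclic siloxane of 13: the C3 CH2O oxygen bound to the C4 SiMe2 group (2,2-dimethyl-1-oxa-2-silacyclopentane fused at C3–C4 of the tetrahydrofuran, configuration as in 13) | COc1ccc(C[C@]23CO[C@@H](c4ccc(OCc5ccccc5)c(OCc5ccccc5)c4)[C@H]2CO[Si]3(C)C)cc1OC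
F3 | step 7 | 3,4-bis(allyloxy)benzaldehyde | C=CCOc1ccc(C=O)cc1OCC=C
F4 | step 7 | (2R,3R,4R)-2-[3,4-bis(allyloxy)phenyl]-3-[(tert-butyldiphenylsilyloxy)methyl]-4-(3,4-dimethoxybenzyl)-4-[dimethyl(phenyl)silyl]tetrahydrofuran | COc1ccc(C[C@]2([Si](C)(C)c3ccccc3)CO[C@@H](c3ccc(OCC=C)c(OCC=C)c3)[C@H]2CO[Si](c2ccccc2)(c2ccccc2)C(C)(C)C)cc1OC
F5 | step 7 | [(2R,3R,4R)-2-[3,4-bis(allyloxy)phenyl]-4-(3,4-dimethoxybenzyl)-4-[dimethyl(phenyl)silyl]tetrahydrofuran-3-yl]methanol (not isolated) | COc1ccc(C[C@]2([Si](C)(C)c3ccccc3)CO[C@@H](c3ccc(OCC=C)c(OCC=C)c3)[C@H]2CO)cc1OC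
F6 | step 7 | (2R,3R,4R)-2-[3,4-bis(allyloxy)phenyl]-4-(3,4-dimethoxybenzyl)-3-(hydroxymethyl)tetrahydrofuran-4-ol | COc1ccc(C[C@]2(O)CO[C@@H](c3ccc(OCC=C)c(OCC=C)c3)[C@H]2CO)cc1OC
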